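**Retrosynthetic overview**

1. The route rests on ring A (C4a, C5, C6, C7, C8, C8a), a fully substituted benzene in which three unlike oxygens (O5–H, O7–Me, the ring C oxygen on C8a) alternate with three unlike carbons (C4a acyl, C6 side chain, C8 prenyl). It is built de novo so that each oxygen is born with a different mask.
2. Last disconnections: ester hydrolysis and O5 dealkylation; ring C by the C3–C4 bond (intramolecular hydroacylation of a C4a aldehyde onto an O-(1-methylallyl) group) after the O1–C2 bond (Mitsunobu, sets C2); the C4a formyl group by ortho-formylation.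
3. Ring A is disconnected at C7–C8 and C8a–C4a ([2+2] of a vinylketene with a siloxyalkyne) and at C6–C7 (six-electron electrocyclisation), giving cyclobutenone 6 and siloxyalkyne 10.
4. Compound 6 comes from 3-propylglutaric anhydride (desymmetrisation sets the side-chain centre) and ethoxyacetylene; 10 comes from methyl 4-methylpent-3-enoate through its ynolate.
5. Ring order: ring A first (step 5), ring C last (step 10).

Key step: step 5

Assumption: the quinidine-series catalyst (DHQD)2AQN is taken to give the (S)-half-ester 2; if the rotation of 2 shows the opposite sense, the pseudoenantiomer (DHQ)2AQN is used under the same conditions.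

**Route**

Step 1
Reactants: 1 3-propylglutaric anhydride
Product: 2 (3S)-3-(2-methoxy-2-oxoethyl)hexanoic acid
Conditions: MeOH (10 equiv), (DHQD)2AQN [hydroquinidine anthraquinone-1,4-diyl diether] (10 mol%), Et2O, −40 °C
Reagents that add atoms: methanol, CO
Why: Cinchona-alkaloid-catalysed enantioselective methanolysis (desymmetrisation) of a prochiral cyclic anhydride, in which the quinuclidine nitrogen activates methanol as a general base and the chiral pocket selects one enantiotopic carbonyl, sets the (S) centre that becomes the benzylic carbon of the target.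

Step 2
Reactants: 2 (3S)-3-(2-methoxy-2-oxoethyl)hexanoic acid
Product: 3 methyl (3R)-3-(2-chloro-2-oxoethyl)hexanoate
Conditions: (COCl)2, DMF (cat.), CH2Cl2, 0 °C → rt; evaporate cold, use crude
Reagents that add atoms: oxalyl chloride, O=C(Cl)C(=O)Cl
Why: Acid chloride formation through chloroiminium activation is run cold and the product is not heated or distilled, so that chloride/methoxide interchange between the two arms through the cyclic anhydride, which would racemise the centre, does not set in (the descriptor changes only by priority).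

Step 3
Reactants: 3 methyl (3R)-3-(2-chloro-2-oxoethyl)hexanoate; 4 ethoxyacetylene
Product: 6 methyl (3R)-3-(2-ethoxy-4-oxocyclobut-2-en-1-yl)hexanoate (both epimers at the ring carbon), via ketene 5 (not isolated)
Conditions: 4 (3 equiv), Et3N (1.3 equiv), Et2O–hexanes, 0 °C → rt, slow addition of 3
Reagents that add atoms: none
Why: Dehydrochlorination gives the monoalkylketene 5, which undergoes the known ketene–alkoxyalkyne [2+2] cycloaddition (ketene carbonyl carbon to the nucleophilic terminal alkyne carbon) with the excess ynol ether faster than it dimerises, giving the 3-ethoxy-4-alkylcyclobutenone as an inconsequential mixture of ring epimers.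

Step 4
Reactants: 7 methyl 4-methylpent-3-enoate
Product: 10 triisopropyl[(5-methylhex-4-en-1-yn-1-yl)oxy]silane, via dibromoenolate 8 (not isolated), via ynolate 9 (not isolated)
Conditions: CH2Br2, LiTMP, THF, −78 °C; LiHMDS; n-BuLi, −78 °C → rt; TIPSCl, −78 °C → rt
Reagents that add atoms: dibromomethane, BrCBr; chlorotriisopropylsilane, CC(C)[Si](Cl)(C(C)C)C(C)C
Why: Kowalski ester homologation stopped at the ynolate (addition of LiCHBr2 to the ester at −78 °C, enolisation, bromine–lithium exchange and 1,2-shift of the prenyl CH2 group with loss of LiBr) gives 9, which the bulky silyl chloride captures on oxygen to give the siloxyalkyne.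

Step 5
Reactants: 6 methyl (3R)-3-(2-ethoxy-4-oxocyclobut-2-en-1-yl)hexanoate; 10 triisopropyl[(5-methylhex-4-en-1-yn-1-yl)oxy]silane
Product: 15 methyl (3R)-3-[2-ethoxy-6-hydroxy-5-(3-methylbut-2-enyl)-4-(triisopropylsilyloxy)phenyl]hexanoate, via vinylketene 11 (not isolated), via vinylcyclobutenone 12 (not isolated), via dienylketene 13 (not isolated), via cyclohexadienone 14 (not isolated)
Conditions: 6 (1.0 equiv), 10 (1.3 equiv), toluene (0.5 M), degassed, sealed tube, 110 °C
Reagents that add atoms: none
Why: Proposed new method: thermal four-electron conrotatory opening of 6, with the C4 alkyl group rotating outwards so that both ring epimers give the same ethoxyvinylketene 11, is followed by a [2+2] cycloaddition in which the electrophilic ketene carbon (future C7) bonds to the prenyl-bearing alkyne carbon (C8) and the ketene α-carbon (C4a) to the siloxy carbon (C8a), giving 12. A second four-electron opening gives dienylketene 13, whose six-electron disrotatory electrocyclisation forms C6–C7 and closes ring A as dienone 14, which tautomerises to phenol 15. The closest known reaction is the Danheiser benzannulation of 3-alkyl- or 3-arylcyclobutenones with trialkylsiloxyalkynes to resorcinol monosilyl ethers, and the known thermal ring expansion of 4-alkenyl-3-alkoxycyclobutenones to alkoxyphenols shows that a 3-alkoxy group is tolerated in the second half of the cascade; the untested element is a 3-alkoxy-4-alkylcyclobutenone as the vinylketene source. No stereocentre is created, since the sp3 ring carbons of 6, 12 and 14 vanish on aromatisation, and the neutral conditions leave the benzylic centre, the ester and the prenyl group untouched. The one selectivity needed, the orientation of the [2+2] step, is secured by the polarisation of the siloxyalkyne (the oxygen makes the prenyl-bearing carbon nucleophilic) against the ketene carbonyl carbon, and the outward rotation of the alkyl group keeps it away from the ketene so that no 1,5-hydrogen shift competes.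

Step 6
Reactants: 15 methyl (3R)-3-[2-ethoxy-6-hydroxy-5-(3-methylbut-2-enyl)-4-(triisopropylsilyloxy)phenyl]hexanoate
Product: 16 methyl (3R)-3-[2-ethoxy-6-methoxy-5-(3-methylbut-2-enyl)-4-(triisopropylsilyloxy)phenyl]hexanoate
Conditions: MeI (5 equiv), K2CO3 (3 equiv), DMF, 0 °C → rt
Reagents that add atoms: iodomethane, CI
Why: Williamson O-methylation of the only free phenol (O7) with a large excess of MeI outruns attack of the phenoxide on the neighbouring ester, and any dihydrocoumarin formed by that lactonisation is returned to 16 by adding MeOH to the same mixture (methanolysis, then methylation), while the hindered aryl silyl ether is stable to carbonate.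

Step 7
Reactants: 16 methyl (3R)-3-[2-ethoxy-6-methoxy-5-(3-methylbut-2-enyl)-4-(triisopropylsilyloxy)phenyl]hexanoate
Product: 17 methyl (3R)-3-[2-ethoxy-4-hydroxy-6-methoxy-5-(3-methylbut-2-enyl)phenyl]hexanoate
Conditions: TBAF, AcOH (1:1), THF, 0 °C
Reagents that add atoms: none
Why: Fluoride-induced cleavage of the aryl silyl ether under acetic acid buffering frees O8a without base-induced ester chemistry or acid-induced cyclisation of the ortho-prenyl phenol.

Step 8
Reactants: 17 methyl (3R)-3-[2-ethoxy-4-hydroxy-6-methoxy-5-(3-methylbut-2-enyl)phenyl]hexanoate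
Product: 19 methyl (3R)-3-[2-ethoxy-3-formyl-4-hydroxy-6-methoxy-5-(3-methylbut-2-enyl)phenyl]hexanoate, via hydroxymethylphenol 18 (not isolated)
Conditions: MgCl2 (2 equiv), Et3N (4 equiv), (CH2O)n (6 equiv), MeCN, 80 °C; cold dilute HCl work-up
Reagents that add atoms: paraformaldehyde (as formaldehyde), C=O
Why: Magnesium-mediated ortho-formylation, in which the magnesium phenoxide delivers formaldehyde to the ortho carbon and the resulting benzylic alkoxide 18 passes hydride to a second formaldehyde, can only occur at C4a because C8 is blocked, and its basic conditions spare the prenyl group.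

Step 9
Reactants: 19 methyl (3R)-3-[2-ethoxy-3-formyl-4-hydroxy-6-methoxy-5-(3-methylbut-2-enyl)phenyl]hexanoate; 20 (R)-but-3-en-2-ol
Product: 21 methyl (3R)-3-[4-[(2S)-but-3-en-2-yloxy]-2-ethoxy-3-formyl-6-methoxy-5-(3-methylbut-2-enyl)phenyl]hexanoate
Conditions: 20 (1.5 equiv), PPh3, DIAD, THF, 0 °C → rt
Reagents that add atoms: none
Why: Mitsunobu etherification of the acidic salicylaldehyde phenol displaces the activated secondary alcohol by SN2 with inversion, so the (R)-alcohol gives the (S)-configured O1–C2 bond.

Step 10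
Reactants: 21 methyl (3R)-3-[4-[(2S)-but-3-en-2-yloxy]-2-ethoxy-3-formyl-6-methoxy-5-(3-methylbut-2-enyl)phenyl]hexanoate
Product: 23 methyl (3R)-3-[(2S,3S)-5-ethoxy-7-methoxy-2,3-dimethyl-8-(3-methylbut-2-enyl)-4-oxo-3,4-dihydro-2H-chromen-6-yl]hexanoate, via cis-chromanone 22 (not isolated)
Conditions: 3-mesityl-5,6,7,8-tetrahydro-4H-cyclohepta[d]thiazol-3-ium perchlorate (20 mol%), DBU (40 mol%), 1,4-dioxane, 120 °C
Reagents that add atoms: none
Why: N-heterocyclic-carbene-catalysed intramolecular hydroacylation of an unactivated terminal alkene (the carbene–aldehyde enaminol adds across the vinyl group in a concerted ene-type step) forms C4–C3 and closes ring C; C3 is then equilibrated through the enol by DBU to the trans (2S,3S) isomer with both methyl groups pseudo-equatorial, and the blocked ortho positions rule out a Claisen rearrangement of the aryl allyl ether.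

Step 11
Reactants: 23 methyl (3R)-3-[(2S,3S)-5-ethoxy-7-methoxy-2,3-dimethyl-8-(3-methylbut-2-enyl)-4-oxo-3,4-dihydro-2H-chromen-6-yl]hexanoate
Product: 25 methyl (3R)-3-[(2S,3S)-5-hydroxy-7-methoxy-2,3-dimethyl-8-(3-methylbut-2-enyl)-4-oxo-3,4-dihydro-2H-chromen-6-yl]hexanoate, via dichloroborate 24 (not isolated)
Conditions: BCl3 (1.5–2 equiv), CH2Cl2, −78 → 0 °C; cold aq. NaHCO3
Reagents that add atoms: none
Why: Chelation-directed ether cleavage, in which BCl3 bridges the C4 carbonyl and the peri O5 oxygen and chloride removes the ethyl group, leaves the non-chelated O7 methyl ether and the ring ether alone, and low temperature with a cold basic quench protects the prenyl alkene from HCl.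

Step 12
Reactants: 25 methyl (3R)-3-[(2S,3S)-5-hydroxy-7-methoxy-2,3-dimethyl-8-(3-methylbut-2-enyl)-4-oxo-3,4-dihydro-2H-chromen-6-yl]hexanoate
Product: 26 (3R)-3-[(2S,3S)-5-hydroxy-7-methoxy-2,3-dimethyl-8-(3-methylbut-2-enyl)-4-oxo-3,4-dihydro-2H-chromen-6-yl]hexanoic acid
Conditions: LiOH·H2O (3 equiv), THF–H2O (3:1), 0 °C → rt; 1 M HCl to pH 3 at 0 °C
Reagents that add atoms: lithium hydroxide, [Li+].[OH-]
Why: Saponification of the unhindered methyl ester is safe for the ring C centres because the deprotonated chelated O5 phenol suppresses enolisation at C3 (so no ring opening at C2) and C3 already has its thermodynamic configuration.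

**Compound list**

1 | 3-propylglutaric anhydride | CCCC1CC(=O)OC(=O)C1 | starting material
2 | (3S)-3-(2-methoxy-2-oxoethyl)hexanoic acid | CCC[C@H](CC(=O)OC)CC(=O)O | intermediate
3 | methyl (3R)-3-(2-chloro-2-oxoethyl)hexanoate | CCC[C@H](CC(=O)OC)CC(=O)Cl | intermediate
4 | ethoxyacetylene | CCOC#C | starting material
5 | methyl (3R)-3-(2-oxoethenyl)hexanoate (ketene) | CCC[C@H](CC(=O)OC)C=C=O | intermediate (not isolated)
6 | methyl (3R)-3-(2-ethoxy-4-oxocyclobut-2-en-1-yl)hexanoate, both ring epimers | CCC[C@H](CC(=O)OC)C1C(OCC)=CC1=O | intermediate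
7 | methyl 4-methylpent-3-enoate | COC(=O)CC=C(C)C | starting material
8 | lithium 1,1-dibromo-5-methylhexa-1,4-dien-2-olate | [Li+].[O-]C(CC=C(C)C)=C(Br)Br | intermediate (not isolated)
9 | lithium 5-methylhex-4-en-1-yn-1-olate | [Li+].[O-]C#CCC=C(C)C | intermediate (not isolated)
10 | triisopropyl[(5-methylhex-4-en-1-yn-1-yl)oxy]silane | CC(C)=CCC#CO[Si](C(C)C)(C(C)C)C(C)C | intermediate
11 | methyl (3R,4Z)-5-ethoxy-7-oxo-3-propylhepta-4,6-dienoate (vinylketene) | CCC[C@H](CC(=O)OC)/C=C(OCC)/C=C=O | intermediate (not isolated)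
12 | methyl (3R,4Z)-5-ethoxy-5-[3-(3-methylbut-2-enyl)-4-oxo-2-(triisopropylsilyloxy)cyclobut-2-en-1-yl]-3-propylpent-4-enoate | CCC[C@H](CC(=O)OC)/C=C(OCC)/C1C(=O)C(CC=C(C)C)=C1O[Si](C(C)C)(C(C)C)C(C)C | intermediate (not isolated)
13 | methyl (3R,4Z,6E)-5-ethoxy-8-(3-methylbut-2-enyl)-9-oxo-3-propyl-7-(triisopropylsilyloxy)nona-4,6,8-trienoate (dienylketene) | CCC[C@H](CC(=O)OC)/C=C(OCC)/C=C(O[Si](C(C)C)(C(C)C)C(C)C)\C(CC=C(C)C)=C=O | intermediate (not isolated)
14 | methyl (3R)-3-[2-ethoxy-5-(3-methylbut-2-enyl)-6-oxo-4-(triisopropylsilyloxy)cyclohexa-2,4-dien-1-yl]hexanoate | CCC[C@H](CC(=O)OC)C1C(=O)C(CC=C(C)C)=C(O[Si](C(C)C)(C(C)C)C(C)C)C=C1OCC | intermediate (not isolated)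
15 | methyl (3R)-3-[2-ethoxy-6-hydroxy-5-(3-methylbut-2-enyl)-4-(triisopropylsilyloxy)phenyl]hexanoate | CCC[C@H](CC(=O)OC)c1c(OCC)cc(O[Si](C(C)C)(C(C)C)C(C)C)c(CC=C(C)C)c1O | intermediate
16 | methyl (3R)-3-[2-ethoxy-6-methoxy-5-(3-methylbut-2-enyl)-4-(triisopropylsilyloxy)phenyl]hexanoate | CCC[C@H](CC(=O)OC)c1c(OCC)cc(O[Si](C(C)C)(C(C)C)C(C)C)c(CC=C(C)C)c1OC | intermediate
17 | methyl (3R)-3-[2-ethoxy-4-hydroxy-6-methoxy-5-(3-methylbut-2-enyl)phenyl]hexanoate | CCC[C@H](CC(=O)OC)c1c(OCC)cc(O)c(CC=C(C)C)c1OC | intermediate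
18 | methyl (3R)-3-[2-ethoxy-4-hydroxy-3-(hydroxymethyl)-6-methoxy-5-(3-methylbut-2-enyl)phenyl]hexanoate | CCC[C@H](CC(=O)OC)c1c(OCC)c(CO)c(O)c(CC=C(C)C)c1OC | intermediate (not isolated)
19 | methyl (3R)-3-[2-ethoxy-3-formyl-4-hydroxy-6-methoxy-5-(3-methylbut-2-enyl)phenyl]hexanoate | CCC[C@H](CC(=O)OC)c1c(OCC)c(C=O)c(O)c(CC=C(C)C)c1OC | intermediate
20 | (R)-but-3-en-2-ol | C[C@@H](O)C=C | starting material
21 | methyl (3R)-3-[4-[(2S)-but-3-en-2-yloxy]-2-ethoxy-3-formyl-6-methoxy-5-(3-methylbut-2-enyl)phenyl]hexanoate | CCC[C@H](CC(=O)OC)c1c(OCC)c(C=O)c(O[C@@H](C)C=C)c(CC=C(C)C)c1OC | intermediate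
22 | methyl (3R)-3-[(2S,3R)-5-ethoxy-7-methoxy-2,3-dimethyl-8-(3-methylbut-2-enyl)-4-oxo-3,4-dihydro-2H-chromen-6-yl]hexanoate (cis) | CCC[C@H](CC(=O)OC)c1c(OCC)c2c(c(CC=C(C)C)c1OC)O[C@@H](C)[C@@H](C)C2=O | intermediate (not isolated)
23 | methyl (3R)-3-[(2S,3S)-5-ethoxy-7-methoxy-2,3-dimethyl-8-(3-methylbut-2-enyl)-4-oxo-3,4-dihydro-2H-chromen-6-yl]hexanoate | CCC[C@H](CC(=O)OC)c1c(OCC)c2c(c(CC=C(C)C)c1OC)O[C@@H](C)[C@H](C)C2=O | intermediate
24 | methyl (3R)-3-[(2S,3S)-5-(dichloroboryloxy)-7-methoxy-2,3-dimethyl-8-(3-methylbut-2-enyl)-4-oxo-3,4-dihydro-2H-chromen-6-yl]hexanoate | CCC[C@H](CC(=O)OC)c1c(OB(Cl)Cl)c2c(c(CC=C(C)C)c1OC)O[C@@H](C)[C@H](C)C2=O | intermediate (not isolated)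
25 | methyl (3R)-3-[(2S,3S)-5-hydroxy-7-methoxy-2,3-dimethyl-8-(3-methylbut-2-enyl)-4-oxo-3,4-dihydro-2H-chromen-6-yl]hexanoate | CCC[C@H](CC(=O)OC)c1c(O)c2c(c(CC=C(C)C)c1OC)O[C@@H](C)[C@H](C)C2=O | intermediate
26 | (3R)-3-[(2S,3S)-5-hydroxy-7-methoxy-2,3-dimethyl-8-(3-methylbut-2-enyl)-4-oxo-3,4-dihydro-2H-chromen-6-yl]hexanoic acid | CCC[C@H](CC(=O)O)c1c(O)c2c(c(CC=C(C)C)c1OC)O[C@@H](C)[C@H](C)C2=O | target

**Step count**

Total steps: 12. Longest linear sequence: 11 (steps 1–3, then 5–12); step 4 is the second branch.

**Steps most likely to fail**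

1. Step 5 (Proposed new method).
 - What may go wrong: the vinylogous-ester stabilisation of 6 may slow ring opening so much that the ketene is lost to dimerisation; an inward rotation of the alkyl group would open a 1,5-hydrogen shift; the siloxyalkyne may isomerise to a silylketene on long heating; the product phenol may lactonise onto the neighbouring ester.
 - Fallback (known chemistry only): every classical entry to this ring must start from a symmetrical phloroglucinol ether, so the fallback branches from no intermediate of the route. It uses none of compounds 1–19, sets out from commercial 3,5-dimethoxyphenol F1, borrows alcohol 20 on the way and comes back to the route at compound 25.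
 - F1 is silylated (TIPSCl, imidazole, DMF) to silyl ether F2.
 - F2 is lithiated between the two methoxy groups (n-BuLi, THF, 0 °C) and transmetalated (MgBr2·OEt2, then CuBr·SMe2). Auxiliary-controlled conjugate addition to enoyl imide F3 (made from (S)-4-phenyloxazolidin-2-one, n-BuLi and (E)-hex-2-enoyl chloride) gives adduct F4 with the (3R) centre; the aryl group enters anti to the phenyl group of the chelated s-cis imide.
 - NaOMe in MeOH gives methyl ester F5, and TBAF gives phenol F6.
 - C-Prenylation of the sodium phenoxide (NaH, prenyl bromide, toluene) gives prenylphenol F7, the O5-methyl analogue of 17. The regiochemistry is unambiguous because the two ortho positions are equivalent.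
 - F7 is taken through the conditions of steps 8–10 to salicylaldehyde F8, allylic ether F9 and 5,7-dimethoxychromanone F10.
 - BCl3 then removes only the chelated O5 methyl group and delivers 25.

2. Step 10.
 - What may go wrong: slow formation of the acyl-anion equivalent at an aldehyde flanked by two alkoxy groups; loss of configuration at C2 through base-induced opening and reclosure of ring C (retro-oxa-Michael) at 120 °C; incomplete cis-to-trans equilibration.
 - Fallback: sets out from 21 and comes back at 23. A thiol-catalysed radical-chain hydroacylation is used (tert-dodecanethiol, 1,1'-azobis(cyclohexanecarbonitrile), chlorobenzene, 100 °C). The thiyl radical abstracts the formyl hydrogen, the aroyl radical cyclises 6-exo onto the vinyl group, and the thiol reduces the primary radical. The conditions are neutral, so C2 is never exposed to hot base. The cis/trans mixture (22 and 23) is then equilibrated with Et3N at room temperature.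

3. Step 9.
 - What may go wrong: slow reaction of a hydrogen-bonded phenol carrying two ortho substituents with a secondary allylic alcohol; attack at the alkene terminus (SN2′) giving the linear crotyl ether; partial loss of configuration through ionisation of the activated allylic alcohol.
 - Fallback: sets out from 19 and comes back at 21. A palladium-catalysed asymmetric allylic etherification is used with methyl (E)-but-2-enyl carbonate, Pd2(dba)3·CHCl3 and the chiral diphosphine N,N'-(cyclohexane-1,2-diyl)bis[2-(diphenylphosphino)benzamide], in CH2Cl2 at rt; the ligand enantiomer is chosen for the (S)-ether. The phenol attacks the substituted terminus of the π-crotyl complex, so C2 is set by the catalyst and not by inversion of 20.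

**Further compounds**

F1 | step 5 | 3,5-dimethoxyphenol (commercial starting point of the fallback) | COc1cc(O)cc(OC)c1
F2 | step 5 | (3,5-dimethoxyphenoxy)triisopropylsilane | COc1cc(OC)cc(O[Si](C(C)C)(C(C)C)C(C)C)c1
F3 | step 5 | (4S)-3-[(2E)-hex-2-enoyl]-4-phenyl-1,3-oxazolidin-2-one | CCC/C=C/C(=O)N1[C@@H](c2ccccc2)COC1=O
F4 | step 5 | (4S)-3-[(3R)-3-[2,6-dimethoxy-4-(triisopropylsilyloxy)phenyl]hexanoyl]-4-phenyl-1,3-oxazolidin-2-one | CCC[C@H](CC(=O)N1[C@@H](c2ccccc2)COC1=O)c1c(OC)cc(O[Si](C(C)C)(C(C)C)C(C)C)cc1OC
F5 | step 5 | methyl (3R)-3-[2,6-dimethoxy-4-(triisopropylsilyloxy)phenyl]hexanoate | CCC[C@H](CC(=O)OC)c1c(OC)cc(O[Si](C(C)C)(C(C)C)C(C)C)cc1OC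
F6 | step 5 | methyl (3R)-3-(4-hydroxy-2,6-dimethoxyphenyl)hexanoate | CCC[C@H](CC(=O)OC)c1c(OC)cc(O)cc1OC
F7 | step 5 | methyl (3R)-3-[4-hydroxy-2,6-dimethoxy-3-(3-methylbut-2-enyl)phenyl]hexanoate | CCC[C@H](CC(=O)OC)c1c(OC)cc(O)c(CC=C(C)C)c1OC
F8 | step 5 | methyl (3R)-3-[3-formyl-4-hydroxy-2,6-dimethoxy-5-(3-methylbut-2-enyl)phenyl]hexanoate | CCC[C@H](CC(=O)OC)c1c(OC)c(C=O)c(O)c(CC=C(C)C)c1OC
F9 | step 5 | methyl (3R)-3-[4-[(2S)-but-3-en-2-yloxy]-3-formyl-2,6-dimethoxy-5-(3-methylbut-2-enyl)phenyl]hexanoate | CCC[C@H](CC(=O)OC)c1c(OC)c(C=O)c(O[C@@H](C)C=C)c(CC=C(C)C)c1OC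
F10 | step 5 | methyl (3R)-3-[(2S,3S)-5,7-dimethoxy-2,3-dimethyl-8-(3-methylbut-2-enyl)-4-oxo-3,4-dihydro-2H-chromen-6-yl]hexanoate | CCC[C@H](CC(=O)OC)c1c(OC)c2c(c(CC=C(C)C)c1OC)O[C@@H](C)[C@H](C)C2=O
F0 | step 10 | none | none
F0 | step 9 | none | none
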